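If product leaves the catalyst by one step, the breakdown of catalyst intermediate C into free catalyst and product, then I could count each set-up in lifetimes of that step.

the same everywhere: substrate 0.19 M; free catalyst 15 mol%; impurity 3.0 mM
- zeta: coupling partner 1.05 equiv; time 30 h; everything together in a closed stirred flask, run for 30 h
- alpha: coupling partner 1.05 equiv; one stirred flow tank at steady state, fed with the mixture as stated, mean residence time 300 h
- epsilon: coupling partner 1.05 equiv; a single well-mixed tank run continuously and read at steady state, 30 h in it on average
- theta: coupling partner 1.05 equiv (fed, over 30.0 h); time 30 h; all but coupling partner at the start; coupling partner goes in evenly over 30.0 h, the run ends at 30 h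

- the set-up with the highest amount of product at the outlet or at the end, in percent of the substrate put in ("none" if the first two lie within 2 percentage points) (zeta / alpha / epsilon / theta / none)
- amount of product at the outlet or at the end, in percent of the substrate put in, zeta
- amount of product at the outlet or at the end, in percent of the substrate put in, alpha
- amount of product at the outlet or at the end, in percent of the substrate put in, epsilon
- amount of product at the outlet or at the end, in percent of the substrate put in, theta

- what is said of product includes idle adduct
- the stated concentrations are those of everything mixed, before any reaction; amounts are the same in each set-up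
- the feed brings no volume worth counting
- run time (zeta): 30 h

    coupling partner + free catalyst ⇌ catalyst intermediate A (K1 = 11.3 M⁻¹, k1 = 7.51 × 10⁻⁴ M⁻¹ s⁻¹)
    catalyst intermediate A ⇌ catalyst intermediate B (K2 = 2.7, k2 = 1.17 × 10⁻⁴ s⁻¹)
    substrate + catalyst intermediate B ⇌ catalyst intermediate C (K3 = 55.9 M⁻¹, k3 = 0.0246 M⁻¹ s⁻¹)
    catalyst intermediate C → free catalyst + product (k4 = 2.90 × 10⁻⁵ s⁻¹)
    coupling partner + product ⇌ idle adduct, settled at all times (K5 = 13 M⁻¹)
    free catalyst + impurity → spent catalyst (k6 = 1.82 M⁻¹ s⁻¹)

First I asked how much catalyst works. At the start of zeta, free catalyst was lost to impurity at a pseudo-first-order rate of 0.00546 s⁻¹ and captured by coupling partner at 1.50 × 10⁻⁴ s⁻¹, so I wrote the impurity off against the catalyst. As fractions of the substrate charge, impurity took 1.58% of the 15 mol% loaded, leaving 13.4% of working catalyst.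

Next I asked which step paces a turn. At the start of zeta, catalyst intermediate C had a half-life of 6.6 h by its breakdown alone, longer than the 1.6 h of catalyst intermediate A by its forward step alone and the 1.29 h that free catalyst lasted against the charged coupling partner by its forward step alone, so I took that breakdown as the rate-limiting step for the start of zeta, and claimed it for no other set-up.

Then I asked how many lifetimes fit. The time given holds 3.13 lifetimes, and catalyst intermediate C cannot exceed the working catalyst. So 42.0% of the substrate charge is the turnover ceiling, the working catalyst fraction times the lifetimes of catalyst intermediate C in the time given. It stood the same for zeta, epsilon and theta. Alpha has ten times the time, so its ceiling of 420% lay above the substrate charge. I committed to alpha as best and stopped there, with ceilings rather than yields.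

The forecast went further than my ceilings, with the ground “Turnover is limited by C → product”. It gave 19.8% for zeta, 74.3% for alpha, 18.6% for epsilon and 13% for theta, with alpha best.

The simulation gave 20.0% for zeta, 74.3% for alpha, 18.6% for epsilon and 12.2% for theta, with alpha best.

The forecast stood 0.80 percentage points above theta. Zeta reached 47.6% of its ceiling and theta 29.1%. The neighbour flask was theta with 3.8 mol% of free catalyst. The same write-off left it 2.22% of working catalyst and a ceiling of 6.96%, and theta's share of that ceiling pointed to 2.03%. Spent catalyst there stood at 41.6% of its catalyst charge, and the neighbour flask gave 2.23% of product, 32.0% of its ceiling.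

The rate constants were chosen freely; no experiment stands behind them.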